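**Retrosynthetic overview**
1. Both benzene rings are purchased as bromophenols; no ring is formed in the route, and the three free OH groups are carried as MOM ethers and released last.
2. Disconnection A: resorcinol aryl–CH2 bond, made last by B-alkyl Suzuki coupling of a terminal alkene (via 9-BBN) with bis-MOM 5-bromoresorcinol.
3. Disconnection B: the C(sp2)–C(sp3) bond next to the alkene, made from an (E)-alkenylzirconocene (hept-1-en-6-yne plus Schwartz reagent) and a primary alkyl bromide; this sets the E geometry.
4. Disconnection C: methoxyphenol aryl–CH2 bond, made first by B-alkyl Suzuki coupling of 7-bromohept-1-ene with MOM-protected 3-bromo-5-methoxyphenol.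

Assumption: the target is achiral, so "single enantiomer" is read as the single (E)-alkene isomer, which is the only stereochemical element.

Numbering covers every compound that contributes non-hydrogen atoms; 9-BBN, Cp2Zr(H)Cl, catalysts and bases appear only in the conditions.

**Step 1**
Reactants: 1, 3-bromo-5-methoxyphenol; 2, chloromethyl methyl ether (MOMCl)
Product: 3, 1-bromo-3-methoxy-5-(methoxymethoxy)benzene
Conditions: MOMCl, i-Pr2NEt, CH2Cl2, 0 °C to rt
Reagents that add atoms: MOMCl (2), COCCl
Why: Simple O-alkylation of the phenol gives a MOM ether that is stable to the boranes, bases and Pd/Zr chemistry used later.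

**Step 2**
Reactants: 3; 4, 7-bromohept-1-ene
Product: 5, 1-(7-bromoheptyl)-3-methoxy-5-(methoxymethoxy)benzene
Conditions: 4, 9-BBN, THF, 0 °C to rt; then 3, PdCl2(dppf) (3 mol %), K3PO4·H2O, DMF/THF, 50 °C
Reagents that add atoms: none beyond reactant 4, C=CCCCCCBr (9-BBN delivers only H)
Why: Anti-Markovnikov hydroboration followed by B-alkyl Suzuki–Miyaura coupling; Pd/dppf inserts into the aryl C–Br bond much faster than into the primary alkyl C–Br bond, so the bromide should survive.

**Step 3**
Reactants: 5; 6, hept-1-en-6-yne
Product: 7, 1-methoxy-3-(methoxymethoxy)-5-[(8E)-tetradeca-8,13-dien-1-yl]benzene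
Conditions: 6 (1.6 equiv), Cp2Zr(H)Cl (1.5 equiv), THF, rt; then 5, Pd(acac)2 (2.5 mol %), LiBr (2 equiv), THF/NMP, 55 °C
Reagents that add atoms: none beyond reactant 6, C#CCCCC=C (Cp2Zr(H)Cl delivers only H)
Why: Syn hydrozirconation of the terminal alkyne (faster than the terminal alkene, and the enyne is kept in excess over Zr–H) gives only the (E)-alkenylzirconocene, which undergoes a Pd-catalysed alkyl Negishi-type coupling with the primary bromide with retention of geometry.

**Step 4**
Reactants: 8, 5-bromobenzene-1,3-diol (5-bromoresorcinol); 2, MOMCl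
Product: 9, 1-bromo-3,5-bis(methoxymethoxy)benzene
Conditions: MOMCl (3 equiv), i-Pr2NEt, CH2Cl2, 0 °C to rt
Reagents that add atoms: MOMCl (2), COCCl (two equivalents incorporated)
Why: Double O-alkylation of the phenols gives the coupling partner for the second Suzuki reaction.

**Step 5**
Reactants: 7; 9
Product: 10, 1-[(8E)-14-[3,5-bis(methoxymethoxy)phenyl]tetradec-8-en-1-yl]-3-methoxy-5-(methoxymethoxy)benzene
Conditions: 7, 9-BBN (1.1 equiv), THF, 0 °C to rt; then 9, PdCl2(dppf) (5 mol %), aq. K3PO4, DMF, 60 °C
Reagents that add atoms: none beyond reactants (9-BBN delivers only H)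
Why: 9-BBN hydroborates the monosubstituted terminal alkene far faster than the internal (E)-1,2-dialkyl alkene, and the B-alkyl Suzuki–Miyaura coupling then forms the second aryl–CH2 bond without touching the alkene geometry.

**Step 6**
Reactants: 10
Product: 11, 5-[(6E)-14-(3-hydroxy-5-methoxyphenyl)tetradec-6-en-1-yl]benzene-1,3-diol
Conditions: HCl (conc., few equiv), MeOH, 50 °C
Reagents that add atoms: none
Why: Acid-catalysed acetal methanolysis removes all three MOM groups while the aryl methyl ether and the isolated (E)-alkene are inert.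

**Compound list**
1 | 3-bromo-5-methoxyphenol | COc1cc(O)cc(Br)c1 | starting material
2 | chloromethyl methyl ether (MOMCl) | COCCl | starting material (reagent)
3 | 1-bromo-3-methoxy-5-(methoxymethoxy)benzene | COCOc1cc(OC)cc(Br)c1 | intermediate
4 | 7-bromohept-1-ene | C=CCCCCCBr | starting material
5 | 1-(7-bromoheptyl)-3-methoxy-5-(methoxymethoxy)benzene | COCOc1cc(OC)cc(CCCCCCCBr)c1 | intermediate
6 | hept-1-en-6-yne | C#CCCCC=C | starting material
7 | 1-methoxy-3-(methoxymethoxy)-5-[(8E)-tetradeca-8,13-dien-1-yl]benzene | COCOc1cc(OC)cc(CCCCCCC/C=C/CCCC=C)c1 | intermediate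
8 | 5-bromobenzene-1,3-diol | Oc1cc(O)cc(Br)c1 | starting material
9 | 1-bromo-3,5-bis(methoxymethoxy)benzene | COCOc1cc(OCOC)cc(Br)c1 | intermediate
10 | 1-[(8E)-14-[3,5-bis(methoxymethoxy)phenyl]tetradec-8-en-1-yl]-3-methoxy-5-(methoxymethoxy)benzene | COCOc1cc(OC)cc(CCCCCCC/C=C/CCCCCc2cc(OCOC)cc(OCOC)c2)c1 | intermediate
11 | 5-[(6E)-14-(3-hydroxy-5-methoxyphenyl)tetradec-6-en-1-yl]benzene-1,3-diol | COc1cc(O)cc(CCCCCCC/C=C/CCCCCc2cc(O)cc(O)c2)c1 | target

**Totals**
Total steps: 6. Longest linear sequence: 5 (steps 1, 2, 3, 5, 6); step 4 is a one-step side branch.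

**Three steps most likely to fail**
1. Step 3 (alkyne-versus-alkene selectivity of hydrozirconation; β-hydride elimination in the alkyl coupling). Fallback: alkylate lithiated hept-1-en-6-yne with bromide 5 (n-BuLi, THF/DMPU) to give the internal alkyne, then set the E-alkene by Na/NH3 trans-reduction. This costs one extra step and gives the same diene 7.
2. Step 2 (the primary alkyl bromide may not survive the basic Pd conditions). Fallback: form the aryl Grignard from 3 and couple it with excess 1,7-dibromoheptane under Li2CuCl4 catalysis (Kochi coupling) to reach 5 without a borane.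
3. Step 5 (incomplete terminal/internal hydroboration selectivity, or Pd–H alkene migration in the late-stage coupling). Fallback: switch to a convergent Julia–Kocienski endgame. Make Ar–(CH2)7–CHO from 3 (Suzuki with oct-7-en-1-ol/9-BBN, then oxidation) and the phenyltetrazolyl sulfone Ar'–(CH2)6–SO2PT from 9 (Suzuki with hex-5-en-1-ol/9-BBN, Mitsunobu with PT-SH, oxidation). Join them with KHMDS in DME at −60 °C to give the E-alkene 10, then deprotect as in step 6.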